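**Plan**
- Locants (target): C1 = CMe2, C2 = CHBr, C3 = alkylidene carbon, C4 = CHCl, C5 = CH2, C6 = CHCl, C7 = exocyclic =CH, C8 = CH2Br.
- Enabling feature: the array C6(Cl)–C5H2–C4(=O) flanking quaternary C1 is a β-chloro ketone in a six-membered ring, which is what one-electron oxidation of a 1-silyloxybicyclo[3.1.0]hexane delivers, C5 being the former cyclopropane methylene.
- Retrosynthesis: cut C2–Br and C8–Br (ene-1,4-diol), then C4–Cl (carbinol from the C4 ketone), then C6–Cl together with ring contraction to the siloxycyclopropane; last remove C5 (CH2I2), C3=C7 (aldol condensation) and the C2 oxygen (conjugate borylation) from 4,4-dimethylcyclopent-2-enone.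
- Forward: the five-membered carbocycle is bought, C7–C8 is joined by borylative aldol and dehydration, the cyclopropane is added across C4–C6, and the six-membered ring arises in step 7 by one-carbon enlargement; C4–Cl and the two C–Br bonds follow.
- Stereochemistry: C2 from ligand-controlled borylation; C6–Cl anti to the pseudoaxial C2 silyl ether; the C4 carbinol anti to C2–OH by hydroxyl-directed hydride delivery, inverted on chlorination; C2 inverted on bromination; alkene geometry (C8 syn to C2) from the E1cB dehydration.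

Key step: step 7

Remarks: names in the compound list carry their own IUPAC locants. The enantiomer of QuinoxP* is chosen to deliver boron to the enone face that gives the (3S)-boronate.

**Route**

Step 1
Reactants: 1 4,4-dimethylcyclopent-2-en-1-one; 2 bis(pinacolato)diboron; 3 (tert-butyldimethylsilyloxy)acetaldehyde
Product: 6 (2R,3S)-2-[2-(tert-butyldimethylsilyloxy)-1-hydroxyethyl]-4,4-dimethyl-3-(4,4,5,5-tetramethyl-1,3,2-dioxaborolan-2-yl)cyclopentan-1-one, via boron enolate 4 (not isolated), via boron aldolate 5 (not isolated)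
Conditions: CuPF6(MeCN)4 (5 mol%), QuinoxP* (6 mol%, of the handedness that delivers the (3S)-boronate), LiOtBu (10 mol%), 2 (1.0 equiv), DMSO/THF, rt; then 3, 0 °C; aq NH4Cl
Reagents that add atoms: bis(pinacolato)diboron (compound 2), CC1(C)OB(OC1(C)C)B1OC(C)(C)C(C)(C)O1
Why: Copper-catalysed asymmetric conjugate borylation places boron on one face of C2 under ligand control and, run without a proton source, turns over through the pinacolboron enolate 4, which is formed regiospecifically at C3 and adds to the aldehyde in an aldol reaction anti to the new C–B bond, the carbinol centre being left as a mixture because step 2 removes it.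

Step 2
Reactants: 6 (2R,3S)-2-[2-(tert-butyldimethylsilyloxy)-1-hydroxyethyl]-4,4-dimethyl-3-(4,4,5,5-tetramethyl-1,3,2-dioxaborolan-2-yl)cyclopentan-1-one
Product: 8 (2E,3R)-2-[2-(tert-butyldimethylsilyloxy)ethylidene]-4,4-dimethyl-3-(4,4,5,5-tetramethyl-1,3,2-dioxaborolan-2-yl)cyclopentan-1-one, via mesylate 7 (not isolated)
Conditions: MsCl, Et3N, CH2Cl2, −20 °C; then DBU, 0 °C to rt
Reagents that add atoms: none
Why: Mesylation followed by E1cB elimination completes the aldol condensation and should give the exocyclic enone with C8 anti to the carbonyl, the preferred E geometry that both carbinol epimers reach through the common enolate, while the C–B bond, which is no leaving group, stays intact.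

Step 3
Reactants: 8 (2E,3R)-2-[2-(tert-butyldimethylsilyloxy)ethylidene]-4,4-dimethyl-3-(4,4,5,5-tetramethyl-1,3,2-dioxaborolan-2-yl)cyclopentan-1-one
Product: 10 (2E,3R)-2-[2-(tert-butyldimethylsilyloxy)ethylidene]-3-hydroxy-4,4-dimethylcyclopentan-1-one, via borate ester 9 (not isolated)
Conditions: NaBO3·4H2O, THF/H2O (1:1), 0 °C to rt
Reagents that add atoms: sodium perborate tetrahydrate, [Na+].[Na+].O[B-]1(O)OO[B-](O)(O)OO1 (anion drawn without water of crystallisation)
Why: Perborate oxidation of the allylic pinacol boronate moves C2 from boron to oxygen with retention of configuration and without allylic transposition, and is mild enough to spare the enone from nucleophilic epoxidation.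

Step 4
Reactants: 10 (2E,3R)-2-[2-(tert-butyldimethylsilyloxy)ethylidene]-3-hydroxy-4,4-dimethylcyclopentan-1-one
Product: 11 (2E,3R)-3-(tert-butyldimethylsilyloxy)-2-[2-(tert-butyldimethylsilyloxy)ethylidene]-4,4-dimethylcyclopentan-1-one
Conditions: TBSOTf, 2,6-lutidine, CH2Cl2, −78 to 0 °C
Reagents that add atoms: tert-butyldimethylsilyl trifluoromethanesulfonate, CC(C)(C)[Si](C)(C)OS(=O)(=O)C(F)(F)F
Why: Silylation with the silyl triflate and a hindered base converts the neopentylic C2 hydroxyl into a robust, bulky ether that later shields one ring face, without touching a stereocentre.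

Step 5
Reactants: 11 (2E,3R)-3-(tert-butyldimethylsilyloxy)-2-[2-(tert-butyldimethylsilyloxy)ethylidene]-4,4-dimethylcyclopentan-1-one
Product: 13 (4R,5E)-4-(tert-butyldimethylsilyloxy)-5-[2-(tert-butyldimethylsilyloxy)ethylidene]-3,3-dimethyl-1-(trimethylsilyloxy)cyclopent-1-ene, via lithium dienolate 12 (not isolated)
Conditions: LiN(iPr)2 (LDA), TMSCl (in situ quench), THF, −78 °C; Et3N, pentane, cold aq NaHCO3
Reagents that add atoms: chlorotrimethylsilane, C[Si](C)(C)Cl
Why: Kinetic enolisation under in situ silylation (Corey internal quench) can only remove a C6 proton, because C3 is an alkylidene carbon and the γ-hydrogens at C8 lie anti to the carbonyl, and so gives the cross-conjugated 2-silyloxydiene.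

Step 6
Reactants: 13 (4R,5E)-4-(tert-butyldimethylsilyloxy)-5-[2-(tert-butyldimethylsilyloxy)ethylidene]-3,3-dimethyl-1-(trimethylsilyloxy)cyclopent-1-ene; 14 diiodomethane
Product: 15 (1S,2E,3R,5R)-3-(tert-butyldimethylsilyloxy)-2-[2-(tert-butyldimethylsilyloxy)ethylidene]-4,4-dimethyl-1-(trimethylsilyloxy)bicyclo[3.1.0]hexane
Conditions: Et2Zn, 14, CH2Cl2, 0 °C to rt; pyridine, then cold aq NaHCO3; used crude
Reagents that add atoms: diiodomethane (compound 14), ICI
Why: Furukawa-modified Simmons–Smith cyclopropanation should attack the electron-rich silyl enol ether double bond in preference to the alkylidene (whose bulky silyl ethers do not direct zinc) and deliver the C5 methylene anti to the C2 silyl ether, although the cyclopropane configuration is erased in step 7 and so does not matter.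

Step 7
Reactants: 15 (1S,2E,3R,5R)-3-(tert-butyldimethylsilyloxy)-2-[2-(tert-butyldimethylsilyloxy)ethylidene]-4,4-dimethyl-1-(trimethylsilyloxy)bicyclo[3.1.0]hexane
Product: 16 (2E,3S,5S)-3-(tert-butyldimethylsilyloxy)-2-[2-(tert-butyldimethylsilyloxy)ethylidene]-5-chloro-4,4-dimethylcyclohexan-1-one
Conditions: FeCl3 (anhydrous, 2.5 equiv), DMF, 0 °C; cold 1 M HCl work-up; used at once
Reagents that add atoms: iron trichloride, Cl[Fe](Cl)Cl
Why: Trivalent iron oxidises the siloxycyclopropane, with loss of the trimethylsilyl group as TMSCl, to a cyclopropyloxy radical whose β-scission breaks the strained internal C4–C6 bond, leaving the C4 ketone and a secondary ring radical at C6 that takes chlorine from a second FeCl3, which ends as FeCl2. The closest known reaction type is the FeCl3/DMF ring enlargement of 1-silyloxybicyclo[n.1.0]alkanes to 3-chlorocycloalkanones (Ito–Saegusa). The six-membered ring is formed by ring enlargement, that is by fragmentation of the bond shared by the two rings so that C5 becomes a ring member, and not by a new cyclisation. The one new stereocentre, C6, is set by the substrate: A(1,3) strain with C8 holds the C2 silyl ether pseudoaxial, so chlorine should reach the planar C6 radical on the face anti to it (2,6-trans, 5S in 16), and both cyclopropane epimers of 15 converge because C4 and C6 lose their configuration. The step needs internal rather than external bond cleavage, which radical stability and strain release secure, and survival of the β-chloro ketone, which the base-free acidic work-up and immediate use of 16 secure.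

Step 8
Reactants: 16 (2E,3S,5S)-3-(tert-butyldimethylsilyloxy)-2-[2-(tert-butyldimethylsilyloxy)ethylidene]-5-chloro-4,4-dimethylcyclohexan-1-one
Product: 17 (2E,3S,5S)-5-chloro-3-hydroxy-2-(2-hydroxyethylidene)-4,4-dimethylcyclohexan-1-one
Conditions: 48% aq HF, MeCN, 0 °C to rt
Reagents that add atoms: none
Why: Acidic fluoride desilylation removes both silyl ethers without base, so the β-chloro ketone cannot lose HCl, and frees the C2 hydroxyl that directs step 9, without touching a stereocentre.

Step 9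
Reactants: 17 (2E,3S,5S)-5-chloro-3-hydroxy-2-(2-hydroxyethylidene)-4,4-dimethylcyclohexan-1-one
Product: 19 (1R,2Z,3S,5S)-5-chloro-2-(2-hydroxyethylidene)-4,4-dimethylcyclohexane-1,3-diol, via alkoxydiacetoxyborohydride 18 (not isolated)
Conditions: Me4NBH(OAc)3, MeCN/AcOH (1:1), −30 to −20 °C; aq sodium potassium tartrate
Reagents that add atoms: none
Why: In this Evans–Saksena reduction the pseudoaxial C2 hydroxyl exchanges onto boron and delivers hydride through a six-membered chair-like transition state to the face of the C4 carbonyl that it occupies, which sets C4 as the 1,3-anti carbinol (1R in 19), a face that an external hydride passing the C2 oxygen would avoid, while the acidic medium protects the β-chloro ketone.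

Step 10
Reactants: 19 (1R,2Z,3S,5S)-5-chloro-2-(2-hydroxyethylidene)-4,4-dimethylcyclohexane-1,3-diol
Product: 20 (6R,8S,9aS)-8-chloro-2,2,9,9-tetramethyl-4,6,7,8,9,9a-hexahydro-2H-1,3-benzodioxepin-6-ol
Conditions: Me2C(OMe)2, PPTS (cat.), CH2Cl2, 0 °C to rt
Reagents that add atoms: 2,2-dimethoxypropane, COC(C)(C)OC
Why: Acid-catalysed acetal exchange can close a ring only across the (Z)-related C2 and C8 hydroxyls (a seven-membered 4,7-dihydro-1,3-dioxepine), since C4–OH is trans to C2–OH on the ring and anti to C8 across the alkene, so this tether leaves C4–OH as the only free hydroxyl and draws the C2 oxygen out of its axial position beside the path that chloride must take.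

Step 11
Reactants: 20 (6R,8S,9aS)-8-chloro-2,2,9,9-tetramethyl-4,6,7,8,9,9a-hexahydro-2H-1,3-benzodioxepin-6-ol
Product: 22 (6S,8S,9aR)-6,8-dichloro-2,2,9,9-tetramethyl-4,6,7,8,9,9a-hexahydro-2H-1,3-benzodioxepine, via alkoxyphosphonium chloride 21 (not isolated)
Conditions: PPh3, hexachloroacetone, CH2Cl2, −10 to 10 °C
Reagents that add atoms: hexachloroacetone, ClC(Cl)(Cl)C(=O)C(Cl)(Cl)Cl
Why: Triphenylphosphine–hexachloroacetone deoxychlorination, a reagent pair known to turn secondary allylic alcohols into chlorides by SN2 with inversion and little allylic transposition, should collapse the alkoxyphosphonium chloride by backside attack and set C4 as the chloride cis to the C2 oxygen (6S in 22).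

Step 12
Reactants: 22 (6S,8S,9aR)-6,8-dichloro-2,2,9,9-tetramethyl-4,6,7,8,9,9a-hexahydro-2H-1,3-benzodioxepine
Product: 23 (1R,3S,5S,6E)-3,5-dichloro-6-(2-hydroxyethylidene)-2,2-dimethylcyclohexan-1-ol
Conditions: AcOH/THF/H2O (3:1:1), rt
Reagents that add atoms: none
Why: Mild aqueous acid should hydrolyse the seven-membered acetonide much faster than it ionises the secondary allylic chloride, releasing the ene-1,4-diol without touching a stereocentre.

Step 13
Reactants: 23 (1R,3S,5S,6E)-3,5-dichloro-6-(2-hydroxyethylidene)-2,2-dimethylcyclohexan-1-ol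
Product: 27 (2S,3Z,4S,6S)-2-bromo-3-(2-bromoethylidene)-4,6-dichloro-1,1-dimethylcyclohexane, via primary alkoxyphosphonium bromide 24 (not isolated), via allylic monobromide 25 (not isolated), via secondary alkoxyphosphonium bromide 26 (not isolated)
Conditions: CBr4, PPh3, CH2Cl2, −20 °C to rt
Reagents that add atoms: carbon tetrabromide, BrC(Br)(Br)Br
Why: In this double Appel reaction the primary allylic hydroxyl is replaced first, and the C2 alkoxyphosphonium, held pseudoaxial and aligned with the alkene π system by A(1,3) strain and unable to undergo E2 because C1 is quaternary and C3 is sp2, is then displaced by bromide in an allylically assisted SN2 with inversion, which sets C2 as the bromide cis to the C6 chlorine (2S in 27).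

**Compound list**

1 | 4,4-dimethylcyclopent-2-en-1-one | CC1(C)CC(=O)C=C1 | starting material
2 | bis(pinacolato)diboron | CC1(C)OB(OC1(C)C)B1OC(C)(C)C(C)(C)O1 | starting material
3 | (tert-butyldimethylsilyloxy)acetaldehyde | CC(C)(C)[Si](C)(C)OCC=O | starting material
4 | boron enolate: 2-{[(3S)-4,4-dimethyl-3-(4,4,5,5-tetramethyl-1,3,2-dioxaborolan-2-yl)cyclopent-1-en-1-yl]oxy}-4,4,5,5-tetramethyl-1,3,2-dioxaborolane | CC1(C)[C@@H](B2OC(C)(C)C(C)(C)O2)C=C(OB3OC(C)(C)C(C)(C)O3)C1 | intermediate (not isolated)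
5 | boron aldolate: (2R,3S)-2-{2-(tert-butyldimethylsilyloxy)-1-[(4,4,5,5-tetramethyl-1,3,2-dioxaborolan-2-yl)oxy]ethyl}-4,4-dimethyl-3-(4,4,5,5-tetramethyl-1,3,2-dioxaborolan-2-yl)cyclopentan-1-one, side-chain centre not controlled | CC1(C)[C@@H](B2OC(C)(C)C(C)(C)O2)[C@H](C(OB3OC(C)(C)C(C)(C)O3)CO[Si](C)(C)C(C)(C)C)C(=O)C1 | intermediate (not isolated)
6 | (2R,3S)-2-[2-(tert-butyldimethylsilyloxy)-1-hydroxyethyl]-4,4-dimethyl-3-(4,4,5,5-tetramethyl-1,3,2-dioxaborolan-2-yl)cyclopentan-1-one, both carbinol epimers | CC1(C)[C@@H](B2OC(C)(C)C(C)(C)O2)[C@H](C(O)CO[Si](C)(C)C(C)(C)C)C(=O)C1 | intermediate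
7 | mesylate: (2R,3S)-2-[2-(tert-butyldimethylsilyloxy)-1-(methanesulfonyloxy)ethyl]-4,4-dimethyl-3-(4,4,5,5-tetramethyl-1,3,2-dioxaborolan-2-yl)cyclopentan-1-one | CC1(C)[C@@H](B2OC(C)(C)C(C)(C)O2)[C@H](C(OS(C)(=O)=O)CO[Si](C)(C)C(C)(C)C)C(=O)C1 | intermediate (not isolated)
8 | (2E,3R)-2-[2-(tert-butyldimethylsilyloxy)ethylidene]-4,4-dimethyl-3-(4,4,5,5-tetramethyl-1,3,2-dioxaborolan-2-yl)cyclopentan-1-one | CC1(C)[C@@H](B2OC(C)(C)C(C)(C)O2)/C(=C\CO[Si](C)(C)C(C)(C)C)C(=O)C1 | intermediate
9 | borate ester: (2E,3R)-2-[2-(tert-butyldimethylsilyloxy)ethylidene]-4,4-dimethyl-3-[(4,4,5,5-tetramethyl-1,3,2-dioxaborolan-2-yl)oxy]cyclopentan-1-one | CC1(C)[C@@H](OB2OC(C)(C)C(C)(C)O2)/C(=C\CO[Si](C)(C)C(C)(C)C)C(=O)C1 | intermediate (not isolated)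
10 | (2E,3R)-2-[2-(tert-butyldimethylsilyloxy)ethylidene]-3-hydroxy-4,4-dimethylcyclopentan-1-one | CC1(C)[C@@H](O)/C(=C\CO[Si](C)(C)C(C)(C)C)C(=O)C1 | intermediate
11 | (2E,3R)-3-(tert-butyldimethylsilyloxy)-2-[2-(tert-butyldimethylsilyloxy)ethylidene]-4,4-dimethylcyclopentan-1-one | CC1(C)[C@@H](O[Si](C)(C)C(C)(C)C)/C(=C\CO[Si](C)(C)C(C)(C)C)C(=O)C1 | intermediate
12 | lithium dienolate: lithium (4R,5E)-4-(tert-butyldimethylsilyloxy)-5-[2-(tert-butyldimethylsilyloxy)ethylidene]-3,3-dimethylcyclopent-1-en-1-olate | CC1(C)[C@@H](O[Si](C)(C)C(C)(C)C)/C(=C\CO[Si](C)(C)C(C)(C)C)C([O-])=C1.[Li+] | intermediate (not isolated)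
13 | (4R,5E)-4-(tert-butyldimethylsilyloxy)-5-[2-(tert-butyldimethylsilyloxy)ethylidene]-3,3-dimethyl-1-(trimethylsilyloxy)cyclopent-1-ene | CC1(C)[C@@H](O[Si](C)(C)C(C)(C)C)/C(=C\CO[Si](C)(C)C(C)(C)C)C(O[Si](C)(C)C)=C1 | intermediate
14 | diiodomethane | ICI | starting material
15 | (1S,2E,3R,5R)-3-(tert-butyldimethylsilyloxy)-2-[2-(tert-butyldimethylsilyloxy)ethylidene]-4,4-dimethyl-1-(trimethylsilyloxy)bicyclo[3.1.0]hexane | CC1(C)[C@@H](O[Si](C)(C)C(C)(C)C)/C(=C\CO[Si](C)(C)C(C)(C)C)[C@]3(O[Si](C)(C)C)C[C@H]13 | intermediate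
16 | (2E,3S,5S)-3-(tert-butyldimethylsilyloxy)-2-[2-(tert-butyldimethylsilyloxy)ethylidene]-5-chloro-4,4-dimethylcyclohexan-1-one | CC1(C)[C@@H](O[Si](C)(C)C(C)(C)C)/C(=C\CO[Si](C)(C)C(C)(C)C)C(=O)C[C@@H]1Cl | intermediate
17 | (2E,3S,5S)-5-chloro-3-hydroxy-2-(2-hydroxyethylidene)-4,4-dimethylcyclohexan-1-one | CC1(C)[C@@H](O)/C(=C\CO)C(=O)C[C@@H]1Cl | intermediate
18 | alkoxydiacetoxyborohydride: tetramethylammonium diacetoxy(hydrido)borate ester of 17 at the ring hydroxyl, configurations as in 17 | CC1(C)[C@@H](O[BH-](OC(C)=O)OC(C)=O)/C(=C\CO)C(=O)C[C@@H]1Cl.C[N+](C)(C)C | intermediate (not isolated)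
19 | (1R,2Z,3S,5S)-5-chloro-2-(2-hydroxyethylidene)-4,4-dimethylcyclohexane-1,3-diol | CC1(C)[C@@H](O)/C(=C\CO)[C@H](O)C[C@@H]1Cl | intermediate
20 | (6R,8S,9aS)-8-chloro-2,2,9,9-tetramethyl-4,6,7,8,9,9a-hexahydro-2H-1,3-benzodioxepin-6-ol (acetonide across the C2 and C8 oxygens) | CC1(C)[C@H]2OC(C)(C)OC/C=C2/[C@H](O)C[C@@H]1Cl | intermediate
21 | alkoxyphosphonium chloride: {[(6R,8S,9aS)-8-chloro-2,2,9,9-tetramethyl-4,6,7,8,9,9a-hexahydro-2H-1,3-benzodioxepin-6-yl]oxy}triphenylphosphonium chloride | CC1(C)[C@H]2OC(C)(C)OC/C=C2/[C@H](O[P+](c3ccccc3)(c4ccccc4)c5ccccc5)C[C@@H]1Cl.[Cl-] | intermediate (not isolated)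
22 | (6S,8S,9aR)-6,8-dichloro-2,2,9,9-tetramethyl-4,6,7,8,9,9a-hexahydro-2H-1,3-benzodioxepine | CC1(C)[C@H]2OC(C)(C)OC/C=C2/[C@@H](Cl)C[C@@H]1Cl | intermediate
23 | (1R,3S,5S,6E)-3,5-dichloro-6-(2-hydroxyethylidene)-2,2-dimethylcyclohexan-1-ol | CC1(C)[C@@H](O)/C(=C\CO)[C@@H](Cl)C[C@@H]1Cl | intermediate
24 | primary alkoxyphosphonium bromide: triphenylphosphonium ether of 23 at the primary (C8) hydroxyl, bromide salt, configurations as in 23 | CC1(C)[C@@H](O)/C(=C\CO[P+](c2ccccc2)(c3ccccc3)c4ccccc4)[C@@H](Cl)C[C@@H]1Cl.[Br-] | intermediate (not isolated)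
25 | allylic monobromide: (1R,3S,5S,6E)-6-(2-bromoethylidene)-3,5-dichloro-2,2-dimethylcyclohexan-1-ol | CC1(C)[C@@H](O)/C(=C\CBr)[C@@H](Cl)C[C@@H]1Cl | intermediate (not isolated)
26 | secondary alkoxyphosphonium bromide: triphenylphosphonium ether of 25 at the ring (C2) hydroxyl, bromide salt, configurations as in 25 | CC1(C)[C@@H](O[P+](c2ccccc2)(c3ccccc3)c4ccccc4)/C(=C\CBr)[C@@H](Cl)C[C@@H]1Cl.[Br-] | intermediate (not isolated)
27 | (2S,3Z,4S,6S)-2-bromo-3-(2-bromoethylidene)-4,6-dichloro-1,1-dimethylcyclohexane | CC1(C)[C@H](Br)/C(=C\CBr)[C@@H](Cl)C[C@@H]1Cl | target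

**Step count and risks**

Total steps: 13. Longest linear sequence: 13 (from 1).

Step 13 is the most likely to fail. Bromide must enter at C2, which is neopentylic as well as allylic, and the displacement may be diverted to allylic transposition (entry at C7) or to ionisation with loss of stereochemical fidelity. Halide exchange at the allylic C4 chloride and cyclo-etherification of the (Z)-ene-1,4-diol are further side paths. The fallback separates the two brominations and replaces the phosphonium leaving group by a small, discrete sulfonate. It sets out from 23: one equivalent of CBr4/PPh3 at −30 °C should stop at the primary bromide 25, which is isolated. Its ring hydroxyl is converted with ClCH2SO2Cl and 2,6-lutidine (CH2Cl2, −20 °C) into (1R,3S,5S,6E)-6-(2-bromoethylidene)-3,5-dichloro-2,2-dimethylcyclohexyl chloromethanesulfonate F1. F1 is displaced with LiBr in acetone at 0 °C by SN2 with inversion, bromide exchange at C8 being degenerate, and the route is rejoined at 27.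

Step 11 is the second risk. Chloride has to enter C4 on the face that carries the C2 oxygen, so the substitution may stall, ionise or run with allylic transposition into the dioxepine ring. The fallback gives up the tether and relies on chemoselectivity and on a free C2 hydroxyl that can hydrogen-bond to the incoming chloride. It sets out from 19: the primary hydroxyl alone is silylated (TBSCl, imidazole, DMF, −20 °C) to (1R,2Z,3S,5S)-2-[2-(tert-butyldimethylsilyloxy)ethylidene]-5-chloro-4,4-dimethylcyclohexane-1,3-diol F2. The C4 hydroxyl, which is far less hindered than the neopentylic C2 hydroxyl, is chlorinated with one equivalent of PPh3/hexachloroacetone to (1R,3S,5S,6E)-6-[2-(tert-butyldimethylsilyloxy)ethylidene]-3,5-dichloro-2,2-dimethylcyclohexan-1-ol F3. Aqueous HF in MeCN then returns to the route at 23.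

Step 1 is the third risk. The copper–boryl species may add to the enolisable aldehyde instead of the hindered enone, the boron enolate may react sluggishly, and enantioselectivity may erode at the β-carbon next to the quaternary centre. The fallback decouples borylation from C–C bond formation and sets out from 1:
- Protic borylation (CuCl, NaOtBu, (R,S)-Josiphos, 2, MeOH, THF) gives (3S)-4,4-dimethyl-3-(4,4,5,5-tetramethyl-1,3,2-dioxaborolan-2-yl)cyclopentan-1-one F4.
- NaBO3·4H2O gives (3S)-3-hydroxy-4,4-dimethylcyclopentan-1-one F5.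
- TBSCl/imidazole gives (3S)-3-(tert-butyldimethylsilyloxy)-4,4-dimethylcyclopentan-1-one F6.
- LiN(iPr)2 at −78 °C should enolise the less hindered α-carbon, away from the quaternary centre, to lithium (3S)-3-(tert-butyldimethylsilyloxy)-4,4-dimethylcyclopent-1-en-1-olate F7.
- Addition of 3 gives the aldol (2S,3S)-3-(tert-butyldimethylsilyloxy)-2-[2-(tert-butyldimethylsilyloxy)-1-hydroxyethyl]-4,4-dimethylcyclopentan-1-one F8.
- MsCl/Et3N forms its mesylate (2R,3S)-3-(tert-butyldimethylsilyloxy)-2-[2-(tert-butyldimethylsilyloxy)-1-(methanesulfonyloxy)ethyl]-4,4-dimethylcyclopentan-1-one F9, and DBU eliminates it to rejoin the route at 11.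

Further compounds
F1 | step 13 | (1R,3S,5S,6E)-6-(2-bromoethylidene)-3,5-dichloro-2,2-dimethylcyclohexyl chloromethanesulfonate | CC1(C)[C@@H](OS(=O)(=O)CCl)/C(=C\CBr)[C@@H](Cl)C[C@@H]1Cl
F2 | step 11 | (1R,2Z,3S,5S)-2-[2-(tert-butyldimethylsilyloxy)ethylidene]-5-chloro-4,4-dimethylcyclohexane-1,3-diol | CC1(C)[C@@H](O)/C(=C\CO[Si](C)(C)C(C)(C)C)[C@H](O)C[C@@H]1Cl
F3 | step 11 | (1R,3S,5S,6E)-6-[2-(tert-butyldimethylsilyloxy)ethylidene]-3,5-dichloro-2,2-dimethylcyclohexan-1-ol | CC1(C)[C@@H](O)/C(=C\CO[Si](C)(C)C(C)(C)C)[C@@H](Cl)C[C@@H]1Cl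
F4 | step 1 | (3S)-4,4-dimethyl-3-(4,4,5,5-tetramethyl-1,3,2-dioxaborolan-2-yl)cyclopentan-1-one | CC1(C)[C@@H](B2OC(C)(C)C(C)(C)O2)CC(=O)C1
F5 | step 1 | (3S)-3-hydroxy-4,4-dimethylcyclopentan-1-one | CC1(C)[C@@H](O)CC(=O)C1
F6 | step 1 | (3S)-3-(tert-butyldimethylsilyloxy)-4,4-dimethylcyclopentan-1-one | CC1(C)[C@@H](O[Si](C)(C)C(C)(C)C)CC(=O)C1
F7 | step 1 | lithium (3S)-3-(tert-butyldimethylsilyloxy)-4,4-dimethylcyclopent-1-en-1-olate | CC1(C)[C@@H](O[Si](C)(C)C(C)(C)C)C=C([O-])C1.[Li+]
F8 | step 1 | (2S,3S)-3-(tert-butyldimethylsilyloxy)-2-[2-(tert-butyldimethylsilyloxy)-1-hydroxyethyl]-4,4-dimethylcyclopentan-1-one | CC1(C)[C@@H](O[Si](C)(C)C(C)(C)C)[C@H](C(O)CO[Si](C)(C)C(C)(C)C)C(=O)C1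
F9 | step 1 | (2R,3S)-3-(tert-butyldimethylsilyloxy)-2-[2-(tert-butyldimethylsilyloxy)-1-(methanesulfonyloxy)ethyl]-4,4-dimethylcyclopentan-1-one | CC1(C)[C@@H](O[Si](C)(C)C(C)(C)C)[C@H](C(OS(C)(=O)=O)CO[Si](C)(C)C(C)(C)C)C(=O)C1
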